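Follow these flasks by the fraction of substrate left, not by the clock.

    substrate + partner → single product + released group (k1 = 1.7 /M/h, Ea1 = 71.0 kJ/mol)
    substrate + partner → other mono adduct + released group (k2 = 3.4 /M/h, Ea2 = 76.0 kJ/mol)
    partner + single product → double product + released group (k3 = 3.4 /M/h, Ea3 = 62.0 kJ/mol)
    partner + other mono adduct → double product + released group (k4 = 3.5 /M/h, Ea4 = 56.0 kJ/mol)
    crystals ⇌ released group, rate k5*(cs5 - [released group]) while solid is left; crystals form when [released group] > cs5 (cs5 = 20 mM, k5 = 0.17 /h)
    (constants at 20 °C)

| flask | substrate | partner | temperature | time |
|---|---|---|---|---|
| alpha | 38 mM | 45.6 mM | 60 °C | 4.0 d |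
| eta | 38 mM | 45.6 mM | 40 °C | 4.0 d |
| theta | 38 mM | 45.6 mM | 20 °C | 4.0 d |

- for released group the crystals are counted in
- as a solid, counted per litre of solution: crystals
- the list of constants is for 20 °C, to be carried to other temperatures by the activation energies

- the best flask by amount of single product, in percent of the substrate charged; "all alike" if 1.5 percentage points covers them all (alpha / eta / theta / all alike)
- amount of single product at the end, in percent of the substrate charged, alpha
- amount of single product at the end, in percent of the substrate charged, eta
- amount of single product at the end, in percent of the substrate charged, theta

Each rate in the first four steps carries c partner as a factor, so dividing one balance by another removed it. I called a the ratio of c substrate to its charge and s the first constant over the sum of the first two. I called q the fourth constant over that sum, and p, the selectivity factor, the third constant over that sum: 0.667 in theta, where s was 0.333 and q was 0.686.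

Single product then follows y = s/(1−p)·(a^p − a), and other mono adduct follows n = (1−s)/(1−q)·(a^q − a).

In theta partner's starting time constant against substrate, 5.16 h, was far shorter than 4.0 d, so I reckoned with the whole 45.6 mM of partner consumed. Each substrate consumed takes one partner and each mono adduct passing on takes another, which gives a = 1 − (cB/cA + y + n)/2.

With y and n at zero, a was 40.0 % in each flask, the charges being alike. Going round twice in theta gave 18.7 %, then 19.2 %, and so y = 14.1 %.

In eta, s, p and q became 0.305, 0.482 and 0.424. The same two rounds gave a = 16.1 %, then 14.4 %, and y = 14.7 %.

In alpha they became 0.281, 0.361 and 0.276, with a = 14.3 %, then 10.3 %, and y = 14.8 %.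

Alpha stood above theta by less than 1.5 percentage points, so my answer was all alike.

The forecast gave 15 %, 14.7 % and 14.1 %, hence all alike, holding that “the single product is set by the selectivity at partner exhaustion rather than by time”.

The flasks gave 15.0 % in alpha, 14.7 % in eta and 14.1 % in theta, so the answer is all alike. At 4.00 d, theta held 19.1 % of its substrate, with partner down to 0.00641 % of its charge. A neighbour of theta charged with 150 mM of substrate ended with 72.5 % of that substrate left. Put on the curve with p = 0.667, this gives 8.19 % of single product, and that neighbour held 8.19 %.

All constants were set for the occasion; the result is computed.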